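**Plan**

1. Retrosynthetic cuts, in order: (a) ring C of each flavanone unit at its acyl–aryl bond (C4''–C4a'' of unit 2, then C4–C4a of unit 1) and at its aryl ether bond (O1''–C8a'', O1–C8a), which leads to a C2-symmetric exo,exo-bis-γ-lactone in which each benzylic oxygen is acylated by the carboxyl group of the other unit; (b) both benzylic C–O bonds, to (2S,3S)-2,3-bis(4-methoxybenzyl)succinic acid; (c) the C3–C3'' bond, to two molecules of one 3-(4-methoxyphenyl)propanoyl oxazolidinone.
2. Forward order: oxidative enolate homocoupling of two molecules of the imide (C3–C3''); double oxidative lactonization (C2–O, C2''–O); lactone 1 opened to an N-methoxy-N-methylamide; ring A of unit 1 attached to O1 by aryne O–H insertion; lactone 2 opened; ring C of unit 2 closed by an aryne annulation; ring C of unit 1 closed by Friedel–Crafts acylation; ether cleavage.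
3. Enabling feature: in unit 2 the oxygen O1'' (on C2'') and the carbonyl carbon C4'' (on C3'') are 1,3-related and end on the adjacent ring A carbons C8a'' and C4a''. A 3,5-dimethoxybenzyne supplies these two carbons; its future 5''-methoxy group directs oxygen to C8a'' and leaves the carbanion on C4a'', next to the amide carbonyl.
4. Stereochemistry: C3 and C3'' come from the (R)-4-benzyloxazolidinone in the homocoupling; C2 and C2'' come from exo-selective lactonization on the cis-fused bicycle. Afterwards no bond to any of the four stereocentres is broken, so the exo,exo-bis-lactone maps with retention onto the 2,3-cis, 2'',3''-cis (all-R) target.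
5. Helpers: the two lactones serve as temporary rings, the N-methoxy-N-methylamide keeps the unit 2 ketone masked until work-up, and the benzyl and 5''-methyl ethers leave together in the last step.

Key step: step 12

Remark: the given structure is read as (2R,3R,2''R,3''R), that is 2,3-cis in both units; unprimed locants denote the 5,7-dihydroxy unit (unit 1), double-primed locants the 5-hydroxy-7-methoxy unit (unit 2).
Assumption: the two 2-(trimethylsilyl)aryl triflates are treated as not purchasable and are made in steps 1 to 4.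

**Route**

Step 1
Reactants: 1 3,5-bis(benzyloxy)phenol
Product: 2 3,5-bis(benzyloxy)-2-bromophenol
Conditions: NBS, CH2Cl2, −78 °C
Reagents that add atoms: N-bromosuccinimide, O=C1CCC(=O)N1Br
Why: Electrophilic aromatic bromination of a phenol, which at low temperature in a non-polar solvent should take place ortho to the free hydroxyl (between OH and OBn); any para isomer is removed here.

Step 2
Reactants: 2 3,5-bis(benzyloxy)-2-bromophenol
Product: 5 3,5-bis(benzyloxy)-2-(trimethylsilyl)phenyl trifluoromethanesulfonate, via trimethylsilyl ether 3 (not isolated), via lithium 2-silylphenolate 4 (not isolated)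
Conditions: (Me3Si)2NH, THF, 70 °C; evaporate; n-BuLi, THF, −100 °C; then (CF3SO2)2O, −100 °C to rt
Reagents that add atoms: hexamethyldisilazane, C[Si](C)(C)N[Si](C)(C)C; trifluoromethanesulfonic anhydride, O=S(=O)(OS(=O)(=O)C(F)(F)F)C(F)(F)F
Why: O-silylation, bromine–lithium exchange and retro-Brook (O-to-C) silyl migration should give the ortho-silyl phenolate, whose O-triflation is the standard entry to 2-(trimethylsilyl)aryl triflates.

Step 3
Reactants: 6 3,5-dimethoxyphenol
Product: 7 2-bromo-3,5-dimethoxyphenol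
Conditions: NBS, CH2Cl2, −78 °C
Reagents that add atoms: N-bromosuccinimide, O=C1CCC(=O)N1Br
Why: Electrophilic aromatic bromination ortho to the free hydroxyl, as in step 1.

Step 4
Reactants: 7 2-bromo-3,5-dimethoxyphenol
Product: 10 3,5-dimethoxy-2-(trimethylsilyl)phenyl trifluoromethanesulfonate, via trimethylsilyl ether 8 (not isolated), via lithium 2-silylphenolate 9 (not isolated)
Conditions: (Me3Si)2NH, THF, 70 °C; evaporate; n-BuLi, THF, −100 °C; then (CF3SO2)2O, −100 °C to rt
Reagents that add atoms: hexamethyldisilazane, C[Si](C)(C)N[Si](C)(C)C; trifluoromethanesulfonic anhydride, O=S(=O)(OS(=O)(=O)C(F)(F)F)C(F)(F)F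
Why: The same silylation, halogen–lithium exchange, retro-Brook rearrangement and triflation sequence as in step 2.

Step 5
Reactants: 11 (R)-4-benzyl-1,3-oxazolidin-2-one; 12 3-(4-methoxyphenyl)propanoyl chloride
Product: 13 (R)-4-benzyl-3-[3-(4-methoxyphenyl)propanoyl]-1,3-oxazolidin-2-one
Conditions: Et3N, DMAP (cat.), CH2Cl2, 0 °C to rt
Reagents that add atoms: none
Why: N-acylation of the oxazolidinone by the acid chloride under nucleophilic catalysis.

Step 6
Reactants: 13 (R)-4-benzyl-3-[3-(4-methoxyphenyl)propanoyl]-1,3-oxazolidin-2-one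
Product: 15 (4R,4'R)-3,3'-[(2S,3S)-2,3-bis(4-methoxybenzyl)butanedioyl]bis(4-benzyl-1,3-oxazolidin-2-one), via lithium Z-enolate 14 (not isolated)
Conditions: LiN(i-Pr)2 (1 equiv per 13), THF, −78 °C; then PhI(OAc)2 (0.5 equiv per 13), −78 °C to rt
Reagents that add atoms: second molecule of 13 as the homocoupling partner, COc1ccc(CCC(=O)N2[C@H](Cc3ccccc3)COC2=O)cc1
Why: Oxidative enolate homocoupling, in which two molecules of 13 are converted into the chelated lithium (Z)-enolate and joined at their α-carbons by the hypervalent iodine oxidant with loss of two electrons; each terminus of the new C3–C3'' bond is formed on the enolate face away from the benzyl group of its own auxiliary, so that the (R)-auxiliary should give the C2-symmetric (S,S)-succinate and not the meso isomer.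

Step 7
Reactants: 15 (4R,4'R)-3,3'-[(2S,3S)-2,3-bis(4-methoxybenzyl)butanedioyl]bis(4-benzyl-1,3-oxazolidin-2-one)
Product: 17 (2S,3S)-2,3-bis(4-methoxybenzyl)butanedioic acid, via dilithium bis(peroxycarboxylate) 16 (not isolated)
Conditions: LiOH, H2O2, THF–H2O, 0 °C; then Na2SO3; then HCl
Reagents that add atoms: hydrogen peroxide, OO
Why: Hydroperoxide cleavage of the N-acyloxazolidinone (attack at the exocyclic carbonyl, sulfite reduction of the peracid) should release the diacid without epimerization of the α-centres and return the auxiliary.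

Step 8
Reactants: 17 (2S,3S)-2,3-bis(4-methoxybenzyl)butanedioic acid
Product: 18 (3R,3aR,6R,6aR)-3,6-bis(4-methoxyphenyl)tetrahydrofuro[3,4-c]furan-1,4-dione (exo,exo-bis-lactone)
Conditions: DDQ, CH2Cl2, 4 Å molecular sieves, rt
Reagents that add atoms: none
Why: Oxidative benzylic lactonization, in which DDQ abstracts hydride from each p-methoxybenzylic CH2 and the cation is captured 5-exo by the γ-carboxyl group of the other half; the (S,S) backbone enforces the cis ring fusion, and each aryl group should take the exo position trans to the neighbouring acyl carbon (the thermodynamic outcome, since the p-methoxybenzylic C–O bond can re-ionize), which sets C2 and C2'' as R.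

Step 9
Reactants: 18 (3R,3aR,6R,6aR)-3,6-bis(4-methoxyphenyl)tetrahydrofuro[3,4-c]furan-1,4-dione
Product: 19 (2R,3R,4R)-4-[(R)-hydroxy(4-methoxyphenyl)methyl]-N-methoxy-2-(4-methoxyphenyl)-N-methyl-5-oxooxolane-3-carboxamide
Conditions: MeNH(OMe)·HCl, i-PrMgCl, THF, −20 °C; then aq. NH4Cl
Reagents that add atoms: N,O-dimethylhydroxylamine hydrochloride, CNOC.Cl
Why: Aminolysis of a lactone by the magnesium amide of N,O-dimethylhydroxylamine, where one equivalent should open only one of the two homotopic lactones because the strained bicycle is more electrophilic than the monocyclic product; no stereocentre is touched.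

Step 10
Reactants: 19 (2R,3R,4R)-4-[(R)-hydroxy(4-methoxyphenyl)methyl]-N-methoxy-2-(4-methoxyphenyl)-N-methyl-5-oxooxolane-3-carboxamide; 5 3,5-bis(benzyloxy)-2-(trimethylsilyl)phenyl trifluoromethanesulfonate
Product: 21 (2R,3R,4R)-4-[(R)-[3,5-bis(benzyloxy)phenoxy](4-methoxyphenyl)methyl]-N-methoxy-2-(4-methoxyphenyl)-N-methyl-5-oxooxolane-3-carboxamide, via 3,5-bis(benzyloxy)benzyne 20 (not isolated)
Conditions: KF, 18-crown-6, THF, −20 °C to rt
Reagents that add atoms: none
Why: O–H insertion of the secondary alcohol into the fluoride-generated aryne (nucleophilic addition, then proton transfer), with oxygen adding at the aryne carbon remote from the neighbouring benzyloxy group to give the 3,5-bis(benzyloxy)phenyl ether; C2 keeps its configuration because its C–O bond is not touched.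

Step 11
Reactants: 21 (2R,3R,4R)-4-[(R)-[3,5-bis(benzyloxy)phenoxy](4-methoxyphenyl)methyl]-N-methoxy-2-(4-methoxyphenyl)-N-methyl-5-oxooxolane-3-carboxamide
Product: 22 potassium (2R,3R,4R)-2-[(R)-[3,5-bis(benzyloxy)phenoxy](4-methoxyphenyl)methyl]-3-[methoxy(methyl)carbamoyl]-4-(4-methoxyphenyl)-4-[(trimethylsilyl)oxy]butanoate
Conditions: KOSiMe3, THF, 0 °C to rt; evaporate
Reagents that add atoms: potassium trimethylsilanolate, C[Si](C)(C)[O-].[K+]
Why: Anhydrous lactone cleavage by silanolate (attack at the acyl carbon, not at the hindered benzylic carbon, then silyl transfer from the silyl ester to the liberated alkoxide) should give the potassium carboxylate with O1'' masked as its trimethylsilyl ether, so that re-lactonization is impossible and C2'' is retained.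

Step 12
Reactants: 22 potassium (2R,3R,4R)-2-[(R)-[3,5-bis(benzyloxy)phenoxy](4-methoxyphenyl)methyl]-3-[methoxy(methyl)carbamoyl]-4-(4-methoxyphenyl)-4-[(trimethylsilyl)oxy]butanoate; 10 3,5-dimethoxy-2-(trimethylsilyl)phenyl trifluoromethanesulfonate
Product: 25 (2R,3R)-3-[3,5-bis(benzyloxy)phenoxy]-2-[(2R,3R)-5,7-dimethoxy-2-(4-methoxyphenyl)-4-oxo-3,4-dihydro-2H-chromen-3-yl]-3-(4-methoxyphenyl)propanoic acid, via 3,5-dimethoxybenzyne 23 (not isolated), via dipotassium tetrahedral adduct 24 (not isolated)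
Conditions: KF, 18-crown-6, THF, 0 °C to rt; then 1 M HCl, 0 °C
Reagents that add atoms: none
Why: Proposed new method: fluoride removes the trimethylsilyl group from O1'' and, from the same pool, converts 10 into 3,5-dimethoxybenzyne 23; the C2'' alkoxide adds to the aryne carbon remote from the neighbouring methoxy group (the future C8a''), which places the aryl carbanion on the carbon flanked by that methoxy group (the future C4a''), and this carbanion attacks the N-methoxy-N-methylamide carbon C4'' to give the tetrahedral adduct 24, which collapses to the ketone only on acidic work-up. The closest known reaction types are the annulation of arynes with salicylate esters to xanthones (phenoxide addition, then acyl capture by the aryl anion) and the Parham cyclization of ortho-lithiated aryl ethers onto N-methoxy-N-methylamides; the extension is to an aliphatic aldol-type alkoxide. Ring C of unit 2 is closed by the C4''–C4a'' bond in a 6-exo-trig addition to the amide carbonyl. No new stereocentre is formed, and C2'' and C3'' keep the R configuration fixed in the bis-lactone because neither the C2''–O1'' bond nor the C3''–H bond is touched, which delivers the 2,3-cis flavanone. The step needs (a) oxygen addition at the distal aryne carbon, secured by the distortion of a 3-alkoxyaryne, (b) alkoxide in preference to carboxylate as the nucleophile, secured by its much higher nucleophilicity and a near-stoichiometric amount of aryne, and (c) acyl capture in preference to proton quench, secured by the aprotic medium, the six-membered transition state and the inertness of the carboxylate. The ketone stays masked in 24 while base is present, so the epimerizable C3'' and the β-aryloxy ketone are never exposed to alkoxide or fluoride.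

Step 13
Reactants: 25 (2R,3R)-3-[3,5-bis(benzyloxy)phenoxy]-2-[(2R,3R)-5,7-dimethoxy-2-(4-methoxyphenyl)-4-oxo-3,4-dihydro-2H-chromen-3-yl]-3-(4-methoxyphenyl)propanoic acid
Product: 27 (2R,2'R,3R,3'R)-5,7-bis(benzyloxy)-5',7'-dimethoxy-2,2'-bis(4-methoxyphenyl)-2,2',3,3'-tetrahydro-4H,4'H-[3,3'-bichromene]-4,4'-dione, via mixed trifluoroacetic anhydride 26 (not isolated)
Conditions: (CF3CO)2O, CH2Cl2, 0 °C
Reagents that add atoms: none
Why: Intramolecular Friedel–Crafts acylation through the mixed anhydride, in which the phloroglucinol-type triether ring is acylated at either of its two equivalent positions ortho to the ether oxygen (six-membered ring closure, C4–C4a) under acidic, non-enolizing conditions, so that no stereocentre should be affected.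

Step 14
Reactants: 27 (2R,2'R,3R,3'R)-5,7-bis(benzyloxy)-5',7'-dimethoxy-2,2'-bis(4-methoxyphenyl)-2,2',3,3'-tetrahydro-4H,4'H-[3,3'-bichromene]-4,4'-dione
Product: 28 (2R,2'R,3R,3'R)-5,5',7-trihydroxy-7'-methoxy-2,2'-bis(4-methoxyphenyl)-2,2',3,3'-tetrahydro-4H,4'H-[3,3'-bichromene]-4,4'-dione (CNP0184936.2)
Conditions: BCl3, C6HMe5, CH2Cl2, −78 to 0 °C; then H2O
Reagents that add atoms: none
Why: Lewis-acid ether cleavage, in which BCl3 should remove both benzyl groups (benzyl cation trapped by pentamethylbenzene) and, through chelation with the C4'' carbonyl, only the peri 5''-methoxy group, while the non-chelated 7''-, 4'- and 4'''-methoxy groups remain and the low temperature avoids ring opening or epimerization at C2/C3.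

**Compound list**

1 | 3,5-bis(benzyloxy)phenol | Oc1cc(OCc2ccccc2)cc(OCc2ccccc2)c1 | starting material
2 | 3,5-bis(benzyloxy)-2-bromophenol | Oc1cc(OCc2ccccc2)cc(OCc2ccccc2)c1Br | intermediate
3 | [3,5-bis(benzyloxy)-2-bromophenoxy]trimethylsilane | C[Si](C)(C)Oc1cc(OCc2ccccc2)cc(OCc2ccccc2)c1Br | intermediate
4 | lithium 3,5-bis(benzyloxy)-2-(trimethylsilyl)phenolate | [Li+].[O-]c1cc(OCc2ccccc2)cc(OCc2ccccc2)c1[Si](C)(C)C | intermediate
5 | 3,5-bis(benzyloxy)-2-(trimethylsilyl)phenyl trifluoromethanesulfonate | C[Si](C)(C)c1c(OCc2ccccc2)cc(OCc2ccccc2)cc1OS(=O)(=O)C(F)(F)F | intermediate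
6 | 3,5-dimethoxyphenol | COc1cc(O)cc(OC)c1 | starting material
7 | 2-bromo-3,5-dimethoxyphenol | COc1cc(O)c(Br)c(OC)c1 | intermediate
8 | (2-bromo-3,5-dimethoxyphenoxy)trimethylsilane | COc1cc(O[Si](C)(C)C)c(Br)c(OC)c1 | intermediate
9 | lithium 3,5-dimethoxy-2-(trimethylsilyl)phenolate | [Li+].[O-]c1cc(OC)cc(OC)c1[Si](C)(C)C | intermediate
10 | 3,5-dimethoxy-2-(trimethylsilyl)phenyl trifluoromethanesulfonate | COc1cc(OC)c([Si](C)(C)C)c(OS(=O)(=O)C(F)(F)F)c1 | intermediate
11 | (R)-4-benzyl-1,3-oxazolidin-2-one | O=C1N[C@H](Cc2ccccc2)CO1 | starting material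
12 | 3-(4-methoxyphenyl)propanoyl chloride | COc1ccc(CCC(=O)Cl)cc1 | starting material
13 | (R)-4-benzyl-3-[3-(4-methoxyphenyl)propanoyl]-1,3-oxazolidin-2-one | COc1ccc(CCC(=O)N2[C@H](Cc3ccccc3)COC2=O)cc1 | intermediate
14 | lithium (Z)-enolate of 13 | COc1ccc(C/C=C(\[O-])N2[C@H](Cc3ccccc3)COC2=O)cc1.[Li+] | intermediate
15 | (4R,4'R)-3,3'-[(2S,3S)-2,3-bis(4-methoxybenzyl)butanedioyl]bis(4-benzyl-1,3-oxazolidin-2-one) | COc1ccc(cc1)C[C@H](C(=O)N1[C@H](Cc2ccccc2)COC1=O)[C@@H](C(=O)N1[C@H](Cc2ccccc2)COC1=O)Cc1ccc(OC)cc1 | intermediate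
16 | dilithium (2S,3S)-2,3-bis(4-methoxybenzyl)butanediperoxoate | COc1ccc(cc1)C[C@H](C(=O)O[O-])[C@@H](C(=O)O[O-])Cc1ccc(OC)cc1.[Li+].[Li+] | intermediate
17 | (2S,3S)-2,3-bis(4-methoxybenzyl)butanedioic acid | COc1ccc(cc1)C[C@H](C(=O)O)[C@@H](C(=O)O)Cc1ccc(OC)cc1 | intermediate
18 | (3R,3aR,6R,6aR)-3,6-bis(4-methoxyphenyl)tetrahydrofuro[3,4-c]furan-1,4-dione | O=C1O[C@@H](c3ccc(OC)cc3)[C@H]2[C@@H]1[C@H](c3ccc(OC)cc3)OC2=O | intermediate
19 | (2R,3R,4R)-4-[(R)-hydroxy(4-methoxyphenyl)methyl]-N-methoxy-2-(4-methoxyphenyl)-N-methyl-5-oxooxolane-3-carboxamide | COc1ccc(cc1)[C@H](O)[C@H]2[C@@H](C(=O)N(C)OC)[C@H](c3ccc(OC)cc3)OC2=O | intermediate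
20 | 3,5-bis(benzyloxy)benzyne (1,3-bis(benzyloxy)-4,5-didehydrobenzene) | C1(OCc2ccccc2)=CC(OCc2ccccc2)=CC#C1 | intermediate
21 | (2R,3R,4R)-4-[(R)-[3,5-bis(benzyloxy)phenoxy](4-methoxyphenyl)methyl]-N-methoxy-2-(4-methoxyphenyl)-N-methyl-5-oxooxolane-3-carboxamide | COc1ccc(cc1)[C@H](Oc1cc(OCc2ccccc2)cc(OCc2ccccc2)c1)[C@H]2[C@@H](C(=O)N(C)OC)[C@H](c3ccc(OC)cc3)OC2=O | intermediate
22 | potassium (2R,3R,4R)-2-[(R)-[3,5-bis(benzyloxy)phenoxy](4-methoxyphenyl)methyl]-3-[methoxy(methyl)carbamoyl]-4-(4-methoxyphenyl)-4-[(trimethylsilyl)oxy]butanoate | COc1ccc(cc1)[C@H](Oc1cc(OCc2ccccc2)cc(OCc2ccccc2)c1)[C@H](C(=O)[O-])[C@@H](C(=O)N(C)OC)[C@@H](O[Si](C)(C)C)c1ccc(OC)cc1.[K+] | intermediate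
23 | 3,5-dimethoxybenzyne (1,3-dimethoxy-4,5-didehydrobenzene) | COC1=CC(OC)=CC#C1 | intermediate
24 | dipotassium (2R,3R)-3-[3,5-bis(benzyloxy)phenoxy]-2-[(2R,3R)-5,7-dimethoxy-4-[methoxy(methyl)amino]-2-(4-methoxyphenyl)-4-oxidochroman-3-yl]-3-(4-methoxyphenyl)propanoate (configuration at C4'' not defined) | COc1ccc(cc1)[C@H](Oc1cc(OCc2ccccc2)cc(OCc2ccccc2)c1)[C@H](C(=O)[O-])[C@H]1C([O-])(N(C)OC)c2c(OC)cc(OC)cc2O[C@H]1c1ccc(OC)cc1.[K+].[K+] | intermediate
25 | (2R,3R)-3-[3,5-bis(benzyloxy)phenoxy]-2-[(2R,3R)-5,7-dimethoxy-2-(4-methoxyphenyl)-4-oxo-3,4-dihydro-2H-chromen-3-yl]-3-(4-methoxyphenyl)propanoic acid | COc1ccc(cc1)[C@H](Oc1cc(OCc2ccccc2)cc(OCc2ccccc2)c1)[C@H](C(=O)O)[C@H]1C(=O)c2c(OC)cc(OC)cc2O[C@H]1c1ccc(OC)cc1 | intermediate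
26 | mixed anhydride of 25 with trifluoroacetic acid | COc1ccc(cc1)[C@H](Oc1cc(OCc2ccccc2)cc(OCc2ccccc2)c1)[C@H](C(=O)OC(=O)C(F)(F)F)[C@H]1C(=O)c2c(OC)cc(OC)cc2O[C@H]1c1ccc(OC)cc1 | intermediate
27 | (2R,2'R,3R,3'R)-5,7-bis(benzyloxy)-5',7'-dimethoxy-2,2'-bis(4-methoxyphenyl)-2,2',3,3'-tetrahydro-4H,4'H-[3,3'-bichromene]-4,4'-dione | COc1ccc([C@@H]2Oc3cc(OCc4ccccc4)cc(OCc4ccccc4)c3C(=O)[C@@H]2[C@H]2C(=O)c3c(OC)cc(OC)cc3O[C@H]2c2ccc(OC)cc2)cc1 | intermediate
28 | (2R,2'R,3R,3'R)-5,5',7-trihydroxy-7'-methoxy-2,2'-bis(4-methoxyphenyl)-2,2',3,3'-tetrahydro-4H,4'H-[3,3'-bichromene]-4,4'-dione | COc1ccc([C@@H]2Oc3cc(O)cc(O)c3C(=O)[C@@H]2[C@H]2C(=O)c3c(O)cc(OC)cc3O[C@H]2c2ccc(OC)cc2)cc1 | target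

**Step count and risks**

Total step count: 14. Longest linear sequence: 10 steps (steps 5 to 14, from 11 and 12 to 28); steps 1 to 4 prepare the two aryne precursors.

Steps most likely to fail:

1. Step 12 (the step that bears the label). The aryl carbanion may be quenched by a proton before it reaches the amide carbonyl, the carboxylate may be arylated in competition with the alkoxide, or the free aldolate may fragment by retro-aldol cleavage before it meets the aryne. The fallback uses known chemistry only and sets out from 21. The remaining lactone is opened with the magnesium amide of N,O-dimethylhydroxylamine (MeNH(OMe)·HCl, i-PrMgCl, THF) to (2R,3R)-2-[(R)-[3,5-bis(benzyloxy)phenoxy](4-methoxyphenyl)methyl]-3-[(R)-hydroxy(4-methoxyphenyl)methyl]-N1,N4-dimethoxy-N1,N4-dimethylbutanediamide F1. Neutral O–H insertion of its alcohol into the aryne from 10 (KF, 18-crown-6, THF) gives the bis(aryl ether) bis(N-methoxy-N-methylamide) F2. LiAlH4 in THF at −78 °C reduces both amides to the dialdehyde F3, and a Pinnick oxidation (NaClO2, NaH2PO4, 2-methyl-2-butene, t-BuOH–H2O) gives the diacid F4. Trifluoroacetic anhydride in CH2Cl2 then closes ring C of both units by double Friedel–Crafts acylation (C4''–C4a'' and C4–C4a), and the sequence comes back to the route at 27.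

2. Step 10. Fluoride may promote re-lactonization of the γ-hydroxy amide back to 18 with loss of the amine, or the hindered secondary alcohol may add too slowly so that the aryne is consumed in other ways. The fallback sets out from 19 and replaces the aryne by a copper-catalysed oxidative etherification: 19 is coupled with potassium [3,5-bis(benzyloxy)phenyl]trifluoroborate F5 (made from the commercial boronic acid and KHF2) under Cu(OAc)2·H2O (divalent copper, catalytic), DMAP, 4 Å molecular sieves and O2 in CH2Cl2 at room temperature. The aryl group is transferred from copper to the alcohol oxygen, the C2–O bond again stays intact, and the sequence comes back to the route at 21.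

3. Step 8. The p-methoxybenzylic cation may lose a proton to give an arylidenesuccinic acid in place of lactonization, or the electron-rich rings may be oxidized further. The fallback sets out from 17 and separates oxidation from ring closure: radical benzylic bromination (NBS, dibenzoyl peroxide, PhCF3, reflux) gives (2S,3S)-2,3-bis[bromo(4-methoxyphenyl)methyl]butanedioic acid F6 (benzylic configuration not controlled). On treatment with NaHCO3 it lactonizes through the p-methoxybenzylic cation under thermodynamic control to the same exo,exo-bis-lactone, and the sequence comes back to the route at 18.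

**Further compounds**

F1 | step 12 | (2R,3R)-2-[(R)-[3,5-bis(benzyloxy)phenoxy](4-methoxyphenyl)methyl]-3-[(R)-hydroxy(4-methoxyphenyl)methyl]-N1,N4-dimethoxy-N1,N4-dimethylbutanediamide | COc1ccc(cc1)[C@H](Oc1cc(OCc2ccccc2)cc(OCc2ccccc2)c1)[C@H](C(=O)N(C)OC)[C@@H](C(=O)N(C)OC)[C@@H](O)c1ccc(OC)cc1
F2 | step 12 | (2R,3R)-2-[(R)-[3,5-bis(benzyloxy)phenoxy](4-methoxyphenyl)methyl]-3-[(R)-(3,5-dimethoxyphenoxy)(4-methoxyphenyl)methyl]-N1,N4-dimethoxy-N1,N4-dimethylbutanediamide | COc1ccc(cc1)[C@H](Oc1cc(OCc2ccccc2)cc(OCc2ccccc2)c1)[C@H](C(=O)N(C)OC)[C@@H](C(=O)N(C)OC)[C@@H](Oc1cc(OC)cc(OC)c1)c1ccc(OC)cc1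
F3 | step 12 | (2R,3R)-2-[(R)-[3,5-bis(benzyloxy)phenoxy](4-methoxyphenyl)methyl]-3-[(R)-(3,5-dimethoxyphenoxy)(4-methoxyphenyl)methyl]butanedial | COc1ccc(cc1)[C@H](Oc1cc(OCc2ccccc2)cc(OCc2ccccc2)c1)[C@H](C=O)[C@@H](C=O)[C@@H](Oc1cc(OC)cc(OC)c1)c1ccc(OC)cc1
F4 | step 12 | (2R,3R)-2-[(R)-[3,5-bis(benzyloxy)phenoxy](4-methoxyphenyl)methyl]-3-[(R)-(3,5-dimethoxyphenoxy)(4-methoxyphenyl)methyl]butanedioic acid | COc1ccc(cc1)[C@H](Oc1cc(OCc2ccccc2)cc(OCc2ccccc2)c1)[C@H](C(=O)O)[C@@H](C(=O)O)[C@@H](Oc1cc(OC)cc(OC)c1)c1ccc(OC)cc1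
F5 | step 10 | potassium [3,5-bis(benzyloxy)phenyl]trifluoroborate | [K+].F[B-](F)(F)c1cc(OCc2ccccc2)cc(OCc2ccccc2)c1
F6 | step 8 | (2S,3S)-2,3-bis[bromo(4-methoxyphenyl)methyl]butanedioic acid | COc1ccc(cc1)C(Br)[C@H](C(=O)O)[C@@H](C(=O)O)C(Br)c1ccc(OC)cc1
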